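**Strategy**

Everything rests on building the middle ring B from open-chain carbon while it is already esterified to ring C. Ring B is an orsellinate: the C1 ester carbon, a free C2 hydroxyl, C3–H, the C4 oxygen that carries ring A, C5–H and C6–CH3. Its meta C2/C4 dioxygenation is exactly what a vinylketene and a siloxyalkyne leave behind, so one benzannulation forms C2–C3, C4–C5 and C1–C2 and delivers the two oxygens differentiated (C2–OH free, C4–O silylated). The precursor is the ring C aryl ester of (E)-5-diazo-3-methyl-4-oxopent-2-enoic acid, reached from an unhindered bromoacetate. Desilylation, acylation by a benzyl-protected ring A acid and hydrogenolysis complete the tridepside.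

Key step: step 9

Assumption: 1-(2,4-dihydroxy-6-methylphenyl)ethanone (25) and acetylene are taken as purchased. The target is achiral; the only stereochemical element in the route is the E geometry of the enoate in 11–13, which disappears on aromatization.

**Route**

Step 1
Reactants: 1 orsellinic acid (2,4-dihydroxy-6-methylbenzoic acid)
Product: 2 benzyl 2,4-dihydroxy-6-methylbenzoate
Conditions: BnBr (1.05 equiv), KHCO3, DMF, rt
Reagents that add atoms: benzyl bromide, BrCc1ccccc1
Why: Carboxylate O-alkylation (SN2 esterification) should be selective because bicarbonate ionizes only the carboxylic acid, and room temperature avoids decarboxylation of the orsellinic acid.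

Step 2
Reactants: 2 benzyl 2,4-dihydroxy-6-methylbenzoate
Product: 3 benzyl 4-(allyloxy)-2-hydroxy-6-methylbenzoate
Conditions: allyl bromide (1.1 equiv), K2CO3, acetone, reflux
Reagents that add atoms: allyl bromide, C=CCBr
Why: Williamson ether synthesis should occur only at the 4-hydroxyl, since the 2-hydroxyl is held in a hydrogen bond to the ester carbonyl and is far less nucleophilic under carbonate in acetone.

Step 3
Reactants: 3 benzyl 4-(allyloxy)-2-hydroxy-6-methylbenzoate
Product: 4 benzyl 4-(allyloxy)-2-(benzyloxy)-6-methylbenzoate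
Conditions: BnBr, K2CO3, DMF, 60 °C
Reagents that add atoms: benzyl bromide, BrCc1ccccc1
Why: A second Williamson etherification under more forcing conditions should alkylate the remaining hydrogen-bonded phenol, the allyl ether and benzyl ester being inert to carbonate.

Step 4
Reactants: 4 benzyl 4-(allyloxy)-2-(benzyloxy)-6-methylbenzoate
Product: 5 benzyl 2-(benzyloxy)-4-hydroxy-6-methylbenzoate
Conditions: Pd(PPh3)4 (cat.), morpholine, THF, rt
Reagents that add atoms: none
Why: Tsuji–Trost deallylation, in which zerovalent palladium ionizes the aryl allyl ether to a pi-allyl complex that morpholine captures, should free the 4-hydroxyl without touching the benzyl ether or benzyl ester.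

Step 5
Reactants: 5 benzyl 2-(benzyloxy)-4-hydroxy-6-methylbenzoate; 6 bromoacetyl bromide
Product: 7 3-(benzyloxy)-4-(benzyloxycarbonyl)-5-methylphenyl bromoacetate
Conditions: pyridine, CH2Cl2, 0 °C
Reagents that add atoms: none
Why: Nucleophilic acyl substitution of the acyl bromide by the only free phenol should give the unhindered aryl bromoacetate, the acyl carbon being far more electrophilic than the CH2Br carbon at 0 °C.

Step 6
Reactants: 7 3-(benzyloxy)-4-(benzyloxycarbonyl)-5-methylphenyl bromoacetate; 8 butane-2,3-dione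
Product: 11 3-(benzyloxy)-4-(benzyloxycarbonyl)-5-methylphenyl (E)-3-methyl-4-oxopent-2-enoate, via phosphonium bromide 9 (not isolated), via phosphorus ylide 10 (not isolated)
Conditions: PPh3, CH2Cl2, rt; then Et3N, butane-2,3-dione (3 equiv), rt to 40 °C
Reagents that add atoms: none
Why: SN2 quaternization of PPh3 and deprotonation give the ester-stabilized ylide, whose Wittig olefination of one carbonyl of the symmetrical diketone (in excess, to avoid double olefination) should give mainly the E enoate with the ester trans to the acetyl group, any Z isomer being removed by chromatography.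

Step 7
Reactants: 11 3-(benzyloxy)-4-(benzyloxycarbonyl)-5-methylphenyl (E)-3-methyl-4-oxopent-2-enoate
Product: 13 3-(benzyloxy)-4-(benzyloxycarbonyl)-5-methylphenyl (E)-5-diazo-3-methyl-4-oxopent-2-enoate, via trifluoroacetyl diketone 12 (not isolated)
Conditions: LiN(SiMe3)2, THF, −78 °C; CF3CO2CH2CF3, −78 °C; aq. HCl work-up; then MsN3, Et3N, H2O (1 equiv), MeCN, rt
Reagents that add atoms: methanesulfonyl azide, CS(=O)(=O)N=[N+]=[N-]
Why: In this detrifluoroacetylative diazo transfer (a Regitz-type transfer), kinetic deprotonation at the acetyl methyl and C-trifluoroacetylation give an activated 1,3-diketone that accepts the diazo group with loss of the trifluoroacetyl group, under conditions that should spare the aryl and benzyl esters and the enoate geometry.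

Step 8
Reactants: 14 acetylene; 15 triisopropylsilyl trifluoromethanesulfonate
Product: 18 (triisopropylsiloxy)ethyne, via lithium acetylide 16 (not isolated), via lithium ethynolate 17 (not isolated)
Conditions: n-BuLi, THF, −78 °C; LiOOt-Bu (from t-BuOOH, LiN(SiMe3)2), −78 to 0 °C; then 15, −78 to 0 °C
Reagents that add atoms: tert-butyl hydroperoxide, CC(C)(C)OO
Why: Electrophilic oxygenation of the lithium acetylide by lithium tert-butyl peroxide should give the ynolate, which the hard and bulky silyl triflate is expected to silylate on oxygen (ynolate O-silylation) to the distillable silyl ynol ether.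

Step 9
Reactants: 13 3-(benzyloxy)-4-(benzyloxycarbonyl)-5-methylphenyl (E)-5-diazo-3-methyl-4-oxopent-2-enoate; 18 (triisopropylsiloxy)ethyne
Product: 23 3-(benzyloxy)-4-(benzyloxycarbonyl)-5-methylphenyl 2-hydroxy-6-methyl-4-(triisopropylsiloxy)benzoate, via vinylketene 19 (not isolated), via vinylcyclobutenone 20 (not isolated), via dienylketene 21 (not isolated), via cyclohexadienone 22 (not isolated)
Conditions: 18 (2.5 equiv), hν (350 nm, Pyrex), degassed ClCH2CH2Cl, rt; then 80 °C
Reagents that add atoms: none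
Why: Long-wavelength light is absorbed only by the diazoketone, which loses N2 and undergoes Wolff rearrangement (1,2-shift of the C6 vinyl carbon from the ketone carbon C2 to the diazo carbon C5) to vinylketene 19, and the electron-poor ketene is captured by the electron-rich siloxyalkyne in a [2+2] cycloaddition that forms C2–C3 and C4–C5 in vinylcyclobutenone 20. Four-electron conrotatory electrocyclic opening of 20 gives dienylketene 21, and ring B is then closed by a thermal six-electron disrotatory electrocyclization that forms C1–C2, after which dienone 22 tautomerizes to the phenol. The closest known reaction type is the second-generation Danheiser benzannulation of unsaturated alpha-diazo ketones with siloxyalkynes to give resorcinol monosilyl ethers. No stereocentre is created, and the E enoate places the ester outside and hydrogen inside at the cyclizing terminus, which favours the six-electron closure. The selectivity needed is regiochemical (the siloxy carbon must end meta to the new hydroxyl), and it is secured by the polarization of the ynol ether, whose unsubstituted nucleophilic carbon bonds to the electrophilic ketene carbonyl carbon. The benzyl ether on ring C removes a phenol that could trap the ketene, and the long wavelength should avoid photo-Fries reaction of the aryl ester.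

Step 10
Reactants: 23 3-(benzyloxy)-4-(benzyloxycarbonyl)-5-methylphenyl 2-hydroxy-6-methyl-4-(triisopropylsiloxy)benzoate
Product: 24 3-(benzyloxy)-4-(benzyloxycarbonyl)-5-methylphenyl 2,4-dihydroxy-6-methylbenzoate
Conditions: Bu4NF, AcOH, THF, 0 °C
Reagents that add atoms: none
Why: Fluoride-induced cleavage of the aryl silyl ether should be fast at 0 °C, and the acetic acid buffer keeps the liberated phenoxide from attacking the aryl ester linkage.

Step 11
Reactants: 25 1-(2,4-dihydroxy-6-methylphenyl)ethanone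
Product: 26 1-[2,4-bis(benzyloxy)-6-methylphenyl]ethanone
Conditions: BnBr (2.4 equiv), K2CO3, DMF, 60 °C
Reagents that add atoms: benzyl bromide, BrCc1ccccc1
Why: Double Williamson etherification, for which heating in DMF is needed because the 2-hydroxyl is hydrogen-bonded to the ketone.

Step 12
Reactants: 26 1-[2,4-bis(benzyloxy)-6-methylphenyl]ethanone
Product: 27 2,4-bis(benzyloxy)-6-methylphenyl acetate
Conditions: mCPBA, CF3CO2H (cat.), CH2Cl2, 0 °C to rt
Reagents that add atoms: 3-chloroperoxybenzoic acid, OOC(=O)c1cccc(Cl)c1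
Why: Baeyer–Villiger oxidation in which the electron-rich, doubly ortho-substituted aryl group should migrate in preference to methyl, so the acetyl group becomes directly the aryl acetate that the target carries at C5 of ring A.

Step 13
Reactants: 27 2,4-bis(benzyloxy)-6-methylphenyl acetate
Product: 29 4,6-bis(benzyloxy)-3-formyl-2-methylphenyl acetate, via iminium salt 28 (not isolated)
Conditions: POCl3, DMF, 0 to 60 °C; then ice-water
Reagents that add atoms: N,N-dimethylformamide, CN(C)C=O; water, O
Why: Vilsmeier–Haack formylation should attack the free position next to the methyl group (para to one benzyloxy, ortho to the other) in preference to the more crowded position between the two benzyloxy groups, as is usual for 3,5-dialkoxytoluenes.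

Step 14
Reactants: 29 4,6-bis(benzyloxy)-3-formyl-2-methylphenyl acetate
Product: 30 3-acetoxy-4,6-bis(benzyloxy)-2-methylbenzoic acid
Conditions: NaClO2, NaH2PO4, 2-methylbut-2-ene, t-BuOH–H2O, rt
Reagents that add atoms: sodium chlorite, [Na+].[O-]Cl=O
Why: Pinnick oxidation converts the hindered aldehyde into the acid at about pH 4, where the acetate and benzyl ethers are stable, and the alkene scavenges hypochlorous acid before it can chlorinate the ring.

Step 15
Reactants: 30 3-acetoxy-4,6-bis(benzyloxy)-2-methylbenzoic acid; 24 3-(benzyloxy)-4-(benzyloxycarbonyl)-5-methylphenyl 2,4-dihydroxy-6-methylbenzoate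
Product: 32 3-(benzyloxy)-4-(benzyloxycarbonyl)-5-methylphenyl 4-{[3-acetoxy-4,6-bis(benzyloxy)-2-methylbenzoyl]oxy}-2-hydroxy-6-methylbenzoate, via acid chloride 31 (not isolated)
Conditions: (COCl)2, DMF (cat.), CH2Cl2, 0 °C to rt; evaporate; then 24, Et3N, DMAP (cat.), CH2Cl2, 0 °C to rt
Reagents that add atoms: none
Why: The acid chloride formed under chloroiminium catalysis acylates the phenol by DMAP-catalysed nucleophilic acyl substitution, and only the 4-hydroxyl of ring B should react because the 2-hydroxyl is locked in a hydrogen bond to the neighbouring ester carbonyl.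

Step 16
Reactants: 32 the fully protected tridepside
Product: 33 4-[(4-{[3-acetoxy-4,6-dihydroxy-2-methylbenzoyl]oxy}-2-hydroxy-6-methylbenzoyl)oxy]-2-hydroxy-6-methylbenzoic acid (target)
Conditions: H2 (1 atm), Pd/C, EtOAc–THF, rt
Reagents that add atoms: none
Why: Hydrogenolysis over Pd/C cleaves the three benzyl ethers and the benzyl ester at their benzylic C–O bonds while aryl esters and the aryl acetate are inert, and the neutral aprotic medium should keep acetyl migration from O5 to O4 of ring A slow.

**Compound list**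

1 | orsellinic acid (2,4-dihydroxy-6-methylbenzoic acid) | Cc1cc(O)cc(O)c1C(=O)O | starting material
2 | benzyl 2,4-dihydroxy-6-methylbenzoate | Cc1cc(O)cc(O)c1C(=O)OCc1ccccc1 | intermediate
3 | benzyl 4-(allyloxy)-2-hydroxy-6-methylbenzoate | C=CCOc1cc(C)c(C(=O)OCc2ccccc2)c(O)c1 | intermediate
4 | benzyl 4-(allyloxy)-2-(benzyloxy)-6-methylbenzoate | C=CCOc1cc(C)c(C(=O)OCc2ccccc2)c(OCc2ccccc2)c1 | intermediate
5 | benzyl 2-(benzyloxy)-4-hydroxy-6-methylbenzoate | Cc1cc(O)cc(OCc2ccccc2)c1C(=O)OCc1ccccc1 | intermediate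
6 | bromoacetyl bromide | BrCC(Br)=O | starting material
7 | 3-(benzyloxy)-4-(benzyloxycarbonyl)-5-methylphenyl bromoacetate | BrCC(=O)Oc1cc(C)c(C(=O)OCc2ccccc2)c(OCc2ccccc2)c1 | intermediate
8 | butane-2,3-dione | CC(=O)C(C)=O | starting material
9 | {2-[3-(benzyloxy)-4-(benzyloxycarbonyl)-5-methylphenoxy]-2-oxoethyl}triphenylphosphonium bromide | [Br-].O=C(C[P+](c1ccccc1)(c1ccccc1)c1ccccc1)Oc1cc(C)c(C(=O)OCc2ccccc2)c(OCc2ccccc2)c1 | intermediate (not isolated)
10 | 3-(benzyloxy)-4-(benzyloxycarbonyl)-5-methylphenyl (triphenylphosphoranylidene)acetate | O=C(C=P(c1ccccc1)(c1ccccc1)c1ccccc1)Oc1cc(C)c(C(=O)OCc2ccccc2)c(OCc2ccccc2)c1 | intermediate (not isolated)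
11 | 3-(benzyloxy)-4-(benzyloxycarbonyl)-5-methylphenyl (E)-3-methyl-4-oxopent-2-enoate | CC(=O)/C(C)=C/C(=O)Oc1cc(C)c(C(=O)OCc2ccccc2)c(OCc2ccccc2)c1 | intermediate
12 | 3-(benzyloxy)-4-(benzyloxycarbonyl)-5-methylphenyl (E)-7,7,7-trifluoro-3-methyl-4,6-dioxohept-2-enoate | O=C(CC(=O)/C(C)=C/C(=O)Oc1cc(C)c(C(=O)OCc2ccccc2)c(OCc2ccccc2)c1)C(F)(F)F | intermediate (not isolated)
13 | 3-(benzyloxy)-4-(benzyloxycarbonyl)-5-methylphenyl (E)-5-diazo-3-methyl-4-oxopent-2-enoate | [N-]=[N+]=CC(=O)/C(C)=C/C(=O)Oc1cc(C)c(C(=O)OCc2ccccc2)c(OCc2ccccc2)c1 | intermediate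
14 | acetylene (ethyne) | C#C | starting material
15 | triisopropylsilyl trifluoromethanesulfonate | CC(C)[Si](OS(=O)(=O)C(F)(F)F)(C(C)C)C(C)C | starting material
16 | lithium acetylide | [Li]C#C | intermediate (not isolated)
17 | lithium ethynolate | [Li]OC#C | intermediate (not isolated)
18 | (triisopropylsiloxy)ethyne | C#CO[Si](C(C)C)(C(C)C)C(C)C | intermediate
19 | 3-(benzyloxy)-4-(benzyloxycarbonyl)-5-methylphenyl (E)-3-methyl-5-oxopenta-2,4-dienoate (vinylketene; ketenyl carbon trans to the ester) | O=C=C/C(C)=C/C(=O)Oc1cc(C)c(C(=O)OCc2ccccc2)c(OCc2ccccc2)c1 | intermediate (not isolated)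
20 | 3-(benzyloxy)-4-(benzyloxycarbonyl)-5-methylphenyl (E)-3-[4-oxo-2-(triisopropylsiloxy)cyclobut-2-en-1-yl]but-2-enoate (racemic at the ring carbon) | O=C1C=C(O[Si](C(C)C)(C(C)C)C(C)C)C1/C(C)=C/C(=O)Oc1cc(C)c(C(=O)OCc2ccccc2)c(OCc2ccccc2)c1 | intermediate (not isolated)
21 | 3-(benzyloxy)-4-(benzyloxycarbonyl)-5-methylphenyl (2E,4E)-3-methyl-7-oxo-5-(triisopropylsiloxy)hepta-2,4,6-trienoate (dienylketene; ketenyl carbon and C3 cis across the 4,5-double bond) | O=C=C\C(O[Si](C(C)C)(C(C)C)C(C)C)=C/C(C)=C/C(=O)Oc1cc(C)c(C(=O)OCc2ccccc2)c(OCc2ccccc2)c1 | intermediate (not isolated)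
22 | 3-(benzyloxy)-4-(benzyloxycarbonyl)-5-methylphenyl 2-methyl-6-oxo-4-(triisopropylsiloxy)cyclohexa-2,4-diene-1-carboxylate (racemic) | O=C1C=C(O[Si](C(C)C)(C(C)C)C(C)C)C=C(C)C1C(=O)Oc1cc(C)c(C(=O)OCc2ccccc2)c(OCc2ccccc2)c1 | intermediate (not isolated)
23 | 3-(benzyloxy)-4-(benzyloxycarbonyl)-5-methylphenyl 2-hydroxy-6-methyl-4-(triisopropylsiloxy)benzoate | Cc1cc(O[Si](C(C)C)(C(C)C)C(C)C)cc(O)c1C(=O)Oc1cc(C)c(C(=O)OCc2ccccc2)c(OCc2ccccc2)c1 | intermediate
24 | 3-(benzyloxy)-4-(benzyloxycarbonyl)-5-methylphenyl 2,4-dihydroxy-6-methylbenzoate | Cc1cc(O)cc(O)c1C(=O)Oc1cc(C)c(C(=O)OCc2ccccc2)c(OCc2ccccc2)c1 | intermediate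
25 | 1-(2,4-dihydroxy-6-methylphenyl)ethanone | CC(=O)c1c(C)cc(O)cc1O | starting material
26 | 1-[2,4-bis(benzyloxy)-6-methylphenyl]ethanone | CC(=O)c1c(C)cc(OCc2ccccc2)cc1OCc1ccccc1 | intermediate
27 | 2,4-bis(benzyloxy)-6-methylphenyl acetate | CC(=O)Oc1c(C)cc(OCc2ccccc2)cc1OCc1ccccc1 | intermediate
28 | N-{[3-acetoxy-4,6-bis(benzyloxy)-2-methylphenyl]methylidene}-N-methylmethanaminium dichlorophosphate | C[N+](C)=Cc1c(C)c(OC(C)=O)c(OCc2ccccc2)cc1OCc1ccccc1.[O-]P(=O)(Cl)Cl | intermediate (not isolated)
29 | 4,6-bis(benzyloxy)-3-formyl-2-methylphenyl acetate | CC(=O)Oc1c(C)c(C=O)c(OCc2ccccc2)cc1OCc1ccccc1 | intermediate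
30 | 3-acetoxy-4,6-bis(benzyloxy)-2-methylbenzoic acid | CC(=O)Oc1c(C)c(C(=O)O)c(OCc2ccccc2)cc1OCc1ccccc1 | intermediate
31 | 3-acetoxy-4,6-bis(benzyloxy)-2-methylbenzoyl chloride | CC(=O)Oc1c(C)c(C(Cl)=O)c(OCc2ccccc2)cc1OCc1ccccc1 | intermediate (not isolated)
32 | 3-(benzyloxy)-4-(benzyloxycarbonyl)-5-methylphenyl 4-{[3-acetoxy-4,6-bis(benzyloxy)-2-methylbenzoyl]oxy}-2-hydroxy-6-methylbenzoate | CC(=O)Oc1c(OCc2ccccc2)cc(OCc2ccccc2)c(C(=O)Oc2cc(C)c(C(=O)Oc3cc(C)c(C(=O)OCc4ccccc4)c(OCc4ccccc4)c3)c(O)c2)c1C | intermediate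
33 | 4-[(4-{[3-acetoxy-4,6-dihydroxy-2-methylbenzoyl]oxy}-2-hydroxy-6-methylbenzoyl)oxy]-2-hydroxy-6-methylbenzoic acid | CC(=O)Oc1c(O)cc(O)c(C(=O)Oc2cc(C)c(C(=O)Oc3cc(C)c(C(=O)O)c(O)c3)c(O)c2)c1C | target

**Step count and risk**

Total step count: 16. Longest linear sequence: 11 (steps 1–7, 9, 10, 15, 16).

Most likely to fail, in order:

Step 9. The vinylketene may be captured by the phenolic hydroxyl of product already formed instead of by the alkyne. The cascade may also stall at cyclobutenone 20, or the alkyne may isomerize to the silylketene during the thermal stage. Fallback, setting out from 1 and 5 and returning at 23: 1 is silylated twice (i-Pr3SiCl, imidazole, DMF) to triisopropylsilyl 2-hydroxy-6-methyl-4-(triisopropylsiloxy)benzoate F1. Mild aqueous hydrolysis (AcOH, THF–H2O) cleaves only the silyl ester to 2-hydroxy-6-methyl-4-(triisopropylsiloxy)benzoic acid F2. Carbodiimide esterification of F2 with phenol 5 (DCC, toluene, rt) would then give 23 by classical depside coupling, the hydrogen-bonded 2-hydroxyl of F2 staying free.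

Step 8. The parent ynolate may be silylated at its unhindered carbon (or the product may undergo a 1,3-silyl shift) to give the silylketene. Monolithium acetylide may also disproportionate on warming, and the volatile product may be lost on isolation. Fallback, setting out from 15 and 13 and returning at 23: purchased lithium (trimethylsilyl)acetylide is oxidized with LiOOt-Bu to lithium 2-(trimethylsilyl)ethynolate F3, whose carbon terminus is blocked. O-Silylation with 15 gives trimethyl{[(triisopropylsilyl)oxy]ethynyl}silane F4. Benzannulation of 13 with this alkyne under the conditions of step 9 would pass through 19 and the silylated counterparts of 20–22: the cyclobutenone F5, the dienylketene F6 and the cyclohexadienone F7. It would give 3-(benzyloxy)-4-(benzyloxycarbonyl)-5-methylphenyl 2-hydroxy-6-methyl-4-(triisopropylsiloxy)-3-(trimethylsilyl)benzoate F8. Ipso-protodesilylation at the doubly oxygen-flanked C3 (CF3CO2H, CH2Cl2, 0 °C) would return 23.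

Step 7. The ketone enolate or the amide base may attack the activated aryl ester, or deprotonation may occur at the vinylogous C3 methyl instead of the acetyl methyl, so that trifluoroacetylation and diazo transfer go astray. Fallback, setting out from 8 and 5 and returning at 13: Wittig reaction of 8 with purchased methyl (triphenylphosphoranylidene)acetate gives methyl (E)-3-methyl-4-oxopent-2-enoate F9. The same two-stage diazo transfer, now on a simple methyl ester, proceeds through methyl (E)-7,7,7-trifluoro-3-methyl-4,6-dioxohept-2-enoate F10 to methyl (E)-5-diazo-3-methyl-4-oxopent-2-enoate F11. Saponification (LiOH, THF–H2O, 0 °C) gives (E)-5-diazo-3-methyl-4-oxopent-2-enoic acid F12. Steglich esterification of F12 with phenol 5 (DCC, DMAP, CH2Cl2, 0 °C) forms the aryl ester only after all strongly basic operations and returns 13.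

**Further compounds**

F1 | step 9 | triisopropylsilyl 2-hydroxy-6-methyl-4-(triisopropylsiloxy)benzoate | Cc1cc(O[Si](C(C)C)(C(C)C)C(C)C)cc(O)c1C(=O)O[Si](C(C)C)(C(C)C)C(C)C
F2 | step 9 | 2-hydroxy-6-methyl-4-(triisopropylsiloxy)benzoic acid | Cc1cc(O[Si](C(C)C)(C(C)C)C(C)C)cc(O)c1C(=O)O
F3 | step 8 | lithium 2-(trimethylsilyl)ethynolate | C[Si](C)(C)C#CO[Li]
F4 | step 8 | trimethyl{[(triisopropylsilyl)oxy]ethynyl}silane | C[Si](C)(C)C#CO[Si](C(C)C)(C(C)C)C(C)C
F5 | step 8 | 3-(benzyloxy)-4-(benzyloxycarbonyl)-5-methylphenyl (E)-3-[4-oxo-2-(triisopropylsiloxy)-3-(trimethylsilyl)cyclobut-2-en-1-yl]but-2-enoate | C[Si](C)(C)C1=C(O[Si](C(C)C)(C(C)C)C(C)C)C(/C(C)=C/C(=O)Oc2cc(C)c(C(=O)OCc3ccccc3)c(OCc3ccccc3)c2)C1=O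
F6 | step 8 | 3-(benzyloxy)-4-(benzyloxycarbonyl)-5-methylphenyl (2E,4E)-3-methyl-7-oxo-5-(triisopropylsiloxy)-6-(trimethylsilyl)hepta-2,4,6-trienoate | O=C=C([Si](C)(C)C)\C(O[Si](C(C)C)(C(C)C)C(C)C)=C/C(C)=C/C(=O)Oc1cc(C)c(C(=O)OCc2ccccc2)c(OCc2ccccc2)c1
F7 | step 8 | 3-(benzyloxy)-4-(benzyloxycarbonyl)-5-methylphenyl 2-methyl-6-oxo-4-(triisopropylsiloxy)-5-(trimethylsilyl)cyclohexa-2,4-diene-1-carboxylate | O=C1C([Si](C)(C)C)=C(O[Si](C(C)C)(C(C)C)C(C)C)C=C(C)C1C(=O)Oc1cc(C)c(C(=O)OCc2ccccc2)c(OCc2ccccc2)c1
F8 | step 8 | 3-(benzyloxy)-4-(benzyloxycarbonyl)-5-methylphenyl 2-hydroxy-6-methyl-4-(triisopropylsiloxy)-3-(trimethylsilyl)benzoate | Cc1cc(O[Si](C(C)C)(C(C)C)C(C)C)c([Si](C)(C)C)c(O)c1C(=O)Oc1cc(C)c(C(=O)OCc2ccccc2)c(OCc2ccccc2)c1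
F9 | step 7 | methyl (E)-3-methyl-4-oxopent-2-enoate | COC(=O)/C=C(C)/C(C)=O
F10 | step 7 | methyl (E)-7,7,7-trifluoro-3-methyl-4,6-dioxohept-2-enoate | COC(=O)/C=C(C)/C(=O)CC(=O)C(F)(F)F
F11 | step 7 | methyl (E)-5-diazo-3-methyl-4-oxopent-2-enoate | COC(=O)/C=C(C)/C(=O)C=[N+]=[N-]
F12 | step 7 | (E)-5-diazo-3-methyl-4-oxopent-2-enoic acid | OC(=O)/C=C(C)/C(=O)C=[N+]=[N-]
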